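## The problem

The target (16) is a 1-aryltetralin lignan. Ring A (C4a–C8a) is a pentasubstituted benzene with 6-OMe, 7-OH and 8-OH, and ring B carries three contiguous stereocentres, C1 (4-hydroxy-3-methoxyphenyl), C2 and C3 (each CH2OH), in the all-trans (1S,2R,3R) arrangement. A synthesis must join ring A to C1 and C4 in the correct orientation, which a Friedel–Crafts-type closure onto a 3-methoxy-4,5-dioxygenated benzyl unit does not guarantee, because both ortho carbons are activated. It must also set C1 absolutely and C2 and C3 relative to it. C1 is the natural control element: the 8-oxygen lies peri to the C1 aryl group and should hold it pseudoaxial, so that it screens one face of ring B at C2. The same peri interaction penalises the all-equatorial conformer of the all-trans array, so C3 is better fixed by a stereospecific addition than by thermodynamic equilibration. The free catechol and guaiacol units oxidise in air, and the doubly benzylic C1–H is open to epimerisation and, while ring B is a 1,4-diene, to dehydrogenation to a naphthalene; the phenols therefore stay masked to the end and strong base is avoided until ring B is saturated. The enabling feature is that ring A, with its 7,8-diol next to the 6-methoxy group, is the aromatic bis-enol of 3-methoxy-1,2-benzoquinone, whose only unsubstituted C=C is the C4a–C8a fusion bond.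

## Retrosynthesis

**16 ⇒ 15.** The four O–benzyl bonds are cut. All hydroxyl groups that need masking (4′-OH, 7-OH, 8-OH, C9′-OH) are carried as benzyl ethers, so one hydrogenolysis ends the route and the oxidation-prone catechol appears only in the last flask. Nothing else in 15 is reducible under these conditions.

**15 ⇒ 13.** The C2–C9 bond is cut. C9 is added as a one-carbon unit to the C2 boronate 13 by insertion of a chloromethyl carbenoid (through 14) and oxidation. The 1,2-shift is retentive, so C2 is not put at risk. The neighbouring option, a [2,3]-sigmatropic transfer of C9 from the C3 oxygen, would leave C3 as an exocyclic alkene that then needs a second hydroboration and a thermodynamic correction at C3, which the peri effect makes unreliable. It would also cost several more steps and a tin reagent.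

**13 ⇒ 10.** The C2–B and C3–H bonds are cut (hydroboration, through 11 and 12). A syn addition of H–B across C2=C3 of 10 from the face anti to the C1 aryl group puts boron on C2 trans to the aryl group and pushes the C3 benzyloxymethyl group to the face opposite boron. One facial choice thus gives the whole all-trans array, and 10 has a single stereocentre. The forward reaction must place boron on the CH carbon (anti-Markovnikov) and deliver a monoalkylborane that can be converted into a boronic ester; monoisopinocampheylborane does both and adds reagent control.

**10 ⇒ 9.** Two O–benzyl bonds on ring A are cut. The catechol 9 is benzylated immediately because it is the most fragile compound of the route.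

**9 ⇒ 7 + 5.** C1–C8a and C4–C4a are cut (Diels–Alder reaction, then tautomerisation of adduct 8). Against a cationic closure of ring B, this cut has three advantages:
- ring A comes from a commercial catechol in one oxidation;
- the 6,7,8-oxygen pattern and its orientation follow from the substitution of quinone 7 rather than from a regiochemical competition;
- both partners are achiral and short to make.

The forward reaction must be a carbo-Diels–Alder reaction at the unsubstituted C=C of 7, with ortho orientation, endo geometry and one quinone face, and the product must be kept from redox exchange with unreacted 7.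

**7 ⇒ 6.** The quinone is the two-electron oxidation product of 3-methoxycatechol 6, made just before use.

**5 ⇒ 4 + 2.** The σ bond between the two alkene units of the diene (the future C2–C3 bond) is cut. A Suzuki–Miyaura coupling of the (E)-styrylboronate 4 with the 2-bromoallyl ether 2 fixes the E geometry and carries the C9′ oxygen as a benzyl ether from the start.

**4 ⇒ 3 and 2 ⇒ 1.** The styryl C=C is cut by a boron–Wittig olefination of commercial O-benzylvanillin 3, and 2 comes from O-benzylation of 2-bromoallyl alcohol 1.

## Roads not taken

**Alternative 1:** The cut is C4–C4a. In the forward sense the C7 phenoxide, generated with KOtBu, would displace a primary sulfonate at C4 through its para carbon and, after tautomerisation of the dienone, give the all-trans tetralin A1.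
- Merits: all three stereocentres would be set beforehand in an open chain by established methods, and the ring closure is regiochemically unambiguous because both ortho positions of the phenoxide are blocked. In stereochemical security this road is better than the chosen one.
- Weak points for this target: the three ring A oxygens must be differentiated, with C7 free and C8 protected; the diarylmethine centre and two further centres must be built in a long linear sequence; and para C-alkylation of a phenoxide through a six-membered transition state competes with elimination and O-alkylation.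
- Comparison: the chosen plan sets against this its brevity (nine steps, ring A from a catechol in one oxidation) and a resolution fallback, and accepts that its key step has no precedent.

**Alternative 2:** The cut is C1–C2. A diarylprolinol silyl ether would turn a C9 aldehyde into its enamine, whose C2 adds in 1,6 fashion to a p-quinone methide at C1, closing ring B and rearomatising the pendant ring to give aldehyde A2.
- Merits: enamine additions to p-quinone methides are an established catalytic asymmetric reaction class, C1 and C2 form together under catalyst control, and the pendant phenol emerges free. In precedent for the asymmetric event this road is ahead of the chosen plan.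
- Weak points: the quinone methide precursor already needs the C8a–C1 bond, that is, arylation of a fully differentiated ring A at its most hindered position; C3 must be set in a separate asymmetric step and must match the catalyst; and a quinone methide tethered to an enolisable aldehyde can isomerise to a styrene.
- Comparison: the chosen plan answers with a much shorter construction of ring A and with C2 and C3 derived from C1 in one substrate-controlled addition.

**Alternative 3:** The cuts are C2–C3 and C1–C8a. Mn(OAc)3 with Cu(OAc)2 would oxidise a ring A benzylmalonate to a C3 radical that adds to the alkene of a protected coniferyl acetate; the benzylic C1 radical or cation then attacks C8a to give the bromo diester A3.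
- Merits: this is the most convergent plan, it uses two phenylpropanoid-type halves and cheap reagents, and the 1,2-trans relation arises on cyclisation. In convergency it beats the chosen route.
- Weak points: it is racemic by nature; a bromine blocking group is needed to steer the ring closure and must later be removed; the geminal diester must be degraded to one CH2OH, which brings back the C3 problem under the unfavourable peri effect; and electron-rich benzyl-protected arenes are themselves oxidised under these conditions.
- Comparison: the chosen plan sets against the convergency a direct handle on absolute configuration and a stereospecific answer for C2 and C3.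

Key step: step 5

## Route

Assumption: tetralin numbering of the target (C1–C8a; C9 and C9′ for the carbons on C2 and C3) is used for all intermediates.

Assumption: the sense of induction of the copper–bis(oxazoline) catalyst on 7 cannot be assigned by analogy, so the ligand antipode (tBu-box = 2,2′-isopropylidenebis(4-tert-butyl-2-oxazoline)) that gives the 1S series is taken to be found in a first screen.

Step 1
Reactants: 1 2-bromoprop-2-en-1-ol (2-bromoallyl alcohol)
Product: 2 benzyl 2-bromoallyl ether
Conditions: NaH, BnBr, Bu4NI (cat.), THF, 0 °C to rt
Reagents that add atoms: benzyl bromide, BrCc1ccccc1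
Why: Williamson ether synthesis; the primary alkoxide is benzylated at 0 °C well before the vinyl bromide can eliminate.

Step 2
Reactants: 3 4-benzyloxy-3-methoxybenzaldehyde (O-benzylvanillin)
Product: 4 (E)-2-[2-(4-benzyloxy-3-methoxyphenyl)ethenyl]-4,4,5,5-tetramethyl-1,3,2-dioxaborolane
Conditions: CH2(Bpin)2, LiTMP, THF, 0 °C; then 3, −78 °C to rt
Reagents that add atoms: bis(4,4,5,5-tetramethyl-1,3,2-dioxaborolan-2-yl)methane, CC1(C)OB(CB2OC(C)(C)C(C)(C)O2)OC1(C)C
Why: Boron–Wittig olefination; the lithiated geminal diboronate adds to the aryl aldehyde and syn B–O elimination should give the (E)-alkenylboronate selectively.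

Step 3
Reactants: 4 (E)-styrylboronate; 2 benzyl 2-bromoallyl ether
Product: 5 (E)-1-(4-benzyloxy-3-methoxyphenyl)-3-(benzyloxymethyl)buta-1,3-diene
Conditions: Pd(PPh3)4 (5 mol%), K2CO3 (2 M aq.), THF, 60 °C, BHT (trace)
Reagents that add atoms: none
Why: Suzuki–Miyaura alkenyl–alkenyl coupling, which proceeds with retention of the E geometry; the 3-substituent favours the s-cis diene needed later.

Step 4
Reactants: 6 3-methoxybenzene-1,2-diol (3-methoxycatechol)
Product: 7 3-methoxy-1,2-benzoquinone
Conditions: NaIO4, H2O–CH2Cl2, 0 °C; organic layer dried (Na2SO4) and used at once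
Reagents that add atoms: none
Why: Periodate oxidation of a catechol to the o-quinone; the quinone is not stored, because o-quinones dimerise, and is carried forward as a cold solution.

Step 5
Reactants: 7 3-methoxy-1,2-benzoquinone; 5 (E)-1-(4-benzyloxy-3-methoxyphenyl)-3-(benzyloxymethyl)buta-1,3-diene
Product: 9 (1S)-1-(4-benzyloxy-3-methoxyphenyl)-3-(benzyloxymethyl)-6-methoxy-1,4-dihydronaphthalene-7,8-diol, via cis-fused endo cycloadduct 8 (not isolated)
Conditions: [Cu(tBu-box)](SbF6)2 (10–20 mol%), 4 Å MS, CH2Cl2, −78 °C, slow addition of 7 to 5 (1.5 equiv); aq. EDTA; then SiO2, CH2Cl2, rt, argon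
Reagents that add atoms: none
Why: Proposed new method: an enantioselective Diels–Alder reaction of an o-benzoquinone acting as carbodienophile under a chelating chiral Lewis acid has no direct precedent; the closest known reaction types are the thermal [4+2] additions of o-benzoquinones to 1,3-dienes through a ring C=C and the Diels–Alder reactions of two-point-binding dienophiles and chelating quinones catalysed by bis(oxazoline) complexes of divalent copper or by lanthanide triflate–pybox complexes. Mechanistically, 7 should bind the square-planar copper centre through both carbonyl oxygens, which lowers the LUMO of the one ring C=C that does not carry the methoxy donor and places a tert-butyl group of the C2-symmetric ligand over one face of that bond. Diene 5 then adds in a concerted, asynchronous, suprafacial [4+2] cycloaddition in which its CH2 terminus (largest HOMO coefficient, reinforced by the 1-aryl and 3-alkyl groups) bonds to the β-carbon of the chelated enone (future C4a) and its ArCH terminus to the α-carbon (future C8a), so ring B closes by intermolecular cycloaddition with C1–C8a and C4–C4a formed in the same event. The doubly enolisable ene-dione 8 then loses both ring-fusion hydrogens by two proton shifts on silica, and the aromatisation of ring A to the catechol makes this irreversible. Because these shifts erase C4a and C8a, C1 is the only stereocentre that survives, and it is controlled by the quinone face left open by the ligand combined with the endo orientation of the diene under the C8 carbonyl. The step therefore needs chemoselectivity for the carbo- over the hetero-Diels–Alder mode (secured by tying up the dione oxygens on copper and by the low temperature), ortho regioselectivity (secured by the matched polarisation of 5 and the chelated enone), and high endo and facial selectivity (secured by the rigid in-plane chelate). Slow addition of 7 to an excess of 5 keeps free quinone scarce and so limits quinone dimerisation and redox exchange with the catechol product.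

Step 6
Reactants: 9 (1S)-1-(4-benzyloxy-3-methoxyphenyl)-3-(benzyloxymethyl)-6-methoxy-1,4-dihydronaphthalene-7,8-diol
Product: 10 (1S)-7,8-bis(benzyloxy)-1-(4-benzyloxy-3-methoxyphenyl)-3-(benzyloxymethyl)-6-methoxy-1,4-dihydronaphthalene
Conditions: BnBr, K2CO3, DMF, rt, argon
Reagents that add atoms: benzyl bromide, BrCc1ccccc1
Why: Williamson O-benzylation of both phenols; carbonate is too weak a base to touch the doubly benzylic C1–H or to shift the 1,4-diene, and exclusion of air protects the catecholate.

Step 7
Reactants: 10 (1S)-7,8-bis(benzyloxy)-1-(4-benzyloxy-3-methoxyphenyl)-3-(benzyloxymethyl)-6-methoxy-1,4-dihydronaphthalene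
Product: 13 (1S,2R,3R)-7,8-bis(benzyloxy)-1-(4-benzyloxy-3-methoxyphenyl)-3-(benzyloxymethyl)-6-methoxy-2-(4,4,5,5-tetramethyl-1,3,2-dioxaborolan-2-yl)-1,2,3,4-tetrahydronaphthalene, via B-alkyl-B-isopinocampheylborane 11 (not isolated), via diethyl boronate 12 (not isolated)
Conditions: IpcBH2 (from (−)-α-pinene), THF, −25 to 0 °C; CH3CHO (excess), 0 °C to rt; pinacol, rt
Reagents that add atoms: monoisopinocampheylborane (IpcBH2), C[C@@H]1[C@@H]([BH2])C[C@H]2C[C@@H]1C2(C)C; pinacol, CC(C)(O)C(C)(C)O
Why: Brown hydroboration with monoisopinocampheylborane, then acetaldehyde-induced loss of α-pinene and transesterification with pinacol. H and B add syn and anti-Markovnikov across C2=C3 from the face anti to the C1 aryl group (held pseudoaxial by peri strain with the 8-benzyloxy group), so boron lands on C2 trans to the aryl group and the C3 benzyloxymethyl group ends up on the face opposite boron, which sets C2 and C3 together. The reagent antipode is chosen so that its own facial preference matches this substrate bias (by analogy with 1-methylcyclohexene, the one from (−)-α-pinene).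

Step 8
Reactants: 13 (1S,2R,3R)-2-boronate
Product: 15 [(1S,2R,3R)-7,8-bis(benzyloxy)-1-(4-benzyloxy-3-methoxyphenyl)-3-(benzyloxymethyl)-6-methoxy-1,2,3,4-tetrahydronaphthalen-2-yl]methanol, via homologated pinacol boronate 14 (not isolated)
Conditions: BrCH2Cl, n-BuLi, THF, −78 °C to rt; then NaOH, H2O2, THF–H2O, 0 °C to rt
Reagents that add atoms: bromochloromethane, ClCBr; hydrogen peroxide, OO
Why: Matteson homologation; chloromethyllithium made in the presence of 13 forms the boronate complex, and the 1,2-shift of C2 from boron to carbon expels chloride with retention at C2. Oxidation of the new primary C–B bond then gives the C9 alcohol without touching a stereocentre.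

Step 9
Reactants: 15 (1S,2R,3R)-tetra-O-benzyl alcohol
Product: 16 (1S,2R,3R)-1-(4-hydroxy-3-methoxyphenyl)-2,3-bis(hydroxymethyl)-6-methoxy-1,2,3,4-tetrahydronaphthalene-7,8-diol (target)
Conditions: H2 (1 atm), Pd/C (10%), EtOAc–MeOH, rt
Reagents that add atoms: none
Why: Hydrogenolysis of three aryl benzyl ethers and one alkyl benzyl ether; the diarylmethine C1–H bears no heteroatom and should not be cleaved, and no stereocentre is involved.

## Compound list

1 | 2-bromoprop-2-en-1-ol (2-bromoallyl alcohol) | OCC(Br)=C | starting material
2 | benzyl 2-bromoallyl ether | C=C(Br)COCc1ccccc1 | intermediate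
3 | 4-benzyloxy-3-methoxybenzaldehyde (O-benzylvanillin) | COc1cc(C=O)ccc1OCc1ccccc1 | starting material
4 | (E)-2-[2-(4-benzyloxy-3-methoxyphenyl)ethenyl]-4,4,5,5-tetramethyl-1,3,2-dioxaborolane | COc1cc(/C=C/B2OC(C)(C)C(C)(C)O2)ccc1OCc1ccccc1 | intermediate
5 | (E)-1-(4-benzyloxy-3-methoxyphenyl)-3-(benzyloxymethyl)buta-1,3-diene | COc1cc(/C=C/C(=C)COCc2ccccc2)ccc1OCc1ccccc1 | intermediate
6 | 3-methoxybenzene-1,2-diol (3-methoxycatechol) | COc1cccc(O)c1O | starting material
7 | 3-methoxy-1,2-benzoquinone | COC1=CC=CC(=O)C1=O | intermediate
8 | (1R,4aR,8aS)-1-(4-benzyloxy-3-methoxyphenyl)-3-(benzyloxymethyl)-6-methoxy-1,4,4a,8a-tetrahydronaphthalene-7,8-dione (cis-fused endo adduct; H-1, H-4a and H-8a on one face) | COc1cc([C@H]2[C@H]3C(=O)C(=O)C(OC)=C[C@H]3CC(COCc3ccccc3)=C2)ccc1OCc1ccccc1 | intermediate (not isolated)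
9 | (1S)-1-(4-benzyloxy-3-methoxyphenyl)-3-(benzyloxymethyl)-6-methoxy-1,4-dihydronaphthalene-7,8-diol | COc1cc([C@H]2c3c(cc(OC)c(O)c3O)CC(COCc3ccccc3)=C2)ccc1OCc1ccccc1 | intermediate
10 | (1S)-7,8-bis(benzyloxy)-1-(4-benzyloxy-3-methoxyphenyl)-3-(benzyloxymethyl)-6-methoxy-1,4-dihydronaphthalene | COc1cc([C@H]2c3c(cc(OC)c(OCc4ccccc4)c3OCc3ccccc3)CC(COCc3ccccc3)=C2)ccc1OCc1ccccc1 | intermediate
11 | (1S,2R,3R)-2-[hydrido(isopinocampheyl)boryl] derivative of the tetra-O-benzyl tetralin (isopinocampheyl group from (−)-α-pinene; B on C2 trans to the aryl group, C3 substituent trans to B) | COc1cc([C@H]2c3c(cc(OC)c(OCc4ccccc4)c3OCc3ccccc3)C[C@@H](COCc3ccccc3)[C@@H]2[BH][C@H]5C[C@H]6C[C@@H]([C@@H]5C)C6(C)C)ccc1OCc1ccccc1 | intermediate (not isolated)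
12 | diethyl [(1S,2R,3R)-7,8-bis(benzyloxy)-1-(4-benzyloxy-3-methoxyphenyl)-3-(benzyloxymethyl)-6-methoxy-1,2,3,4-tetrahydronaphthalen-2-yl]boronate | COc1cc([C@H]2c3c(cc(OC)c(OCc4ccccc4)c3OCc3ccccc3)C[C@@H](COCc3ccccc3)[C@@H]2B(OCC)OCC)ccc1OCc1ccccc1 | intermediate (not isolated)
13 | (1S,2R,3R)-7,8-bis(benzyloxy)-1-(4-benzyloxy-3-methoxyphenyl)-3-(benzyloxymethyl)-6-methoxy-2-(4,4,5,5-tetramethyl-1,3,2-dioxaborolan-2-yl)-1,2,3,4-tetrahydronaphthalene | COc1cc([C@H]2c3c(cc(OC)c(OCc4ccccc4)c3OCc3ccccc3)C[C@@H](COCc3ccccc3)[C@@H]2B5OC(C)(C)C(C)(C)O5)ccc1OCc1ccccc1 | intermediate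
14 | (1S,2R,3R)-7,8-bis(benzyloxy)-1-(4-benzyloxy-3-methoxyphenyl)-3-(benzyloxymethyl)-6-methoxy-2-[(4,4,5,5-tetramethyl-1,3,2-dioxaborolan-2-yl)methyl]-1,2,3,4-tetrahydronaphthalene | COc1cc([C@H]2c3c(cc(OC)c(OCc4ccccc4)c3OCc3ccccc3)C[C@@H](COCc3ccccc3)[C@@H]2CB5OC(C)(C)C(C)(C)O5)ccc1OCc1ccccc1 | intermediate (not isolated)
15 | [(1S,2R,3R)-7,8-bis(benzyloxy)-1-(4-benzyloxy-3-methoxyphenyl)-3-(benzyloxymethyl)-6-methoxy-1,2,3,4-tetrahydronaphthalen-2-yl]methanol (all-trans) | COc1cc([C@H]2c3c(cc(OC)c(OCc4ccccc4)c3OCc3ccccc3)C[C@@H](COCc3ccccc3)[C@@H]2CO)ccc1OCc1ccccc1 | intermediate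
16 | (1S,2R,3R)-1-(4-hydroxy-3-methoxyphenyl)-2,3-bis(hydroxymethyl)-6-methoxy-1,2,3,4-tetrahydronaphthalene-7,8-diol (CNP0219328.1, all-trans) | COc1cc([C@H]2c3c(cc(OC)c(O)c3O)C[C@@H](CO)[C@@H]2CO)ccc1O | target

## Step count and risks

Total step count: 9. Longest linear sequence: 7 steps (3 → 4 → 5 → 9 → 10 → 13 → 15 → 16; the branch from 1 is equally long, the branch from 6 has 6 steps).

**Step 5 (key step, proposed new method).** Several things may go wrong:
- loss of chemoselectivity, through hetero-Diels–Alder addition at the dione or electron transfer from the electron-rich diene;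
- poor facial or endo selectivity, because the reacting C=C lies far from the ligand, an uncatalysed background reaction is likely, and the quinone may chelate through one carbonyl and the methoxy oxygen instead;
- redox exchange between the catechol product and unreacted quinone, leading to dehydrogenation of ring B;
- product inhibition, since the ene-dione adduct is itself a chelating 1,2-diketone.

Fallback with known chemistry: setting out from 7 and 5, the thermal, uncatalysed cycloaddition (CH2Cl2, −20 °C to rt) should give the racemic cis-fused endo cycloadduct F1, which tautomerises on silica to the racemic dihydronaphthalenediol F2. Benzylation as in step 6 gives the racemic tetra-O-benzyl dihydronaphthalene F3, and preparative chromatography on a chiral stationary phase (cellulose tris(3,5-dimethylphenylcarbamate)) separates it into 10 and the (1R) enantiomer of the tetra-O-benzyl dihydronaphthalene F4, which is set aside. The route is rejoined at 10.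

**Step 7.** The hydroboration may stall or leak to the wrong face, because C2 lies next to the congested C1 and IpcBH2 is bulky, and the substrate–reagent pairing may turn out mismatched; removal of the isopinocampheyl group may also be incomplete. Fallback: setting out from 10, a hydroformylation (Rh(acac)(CO)2, tris(2,4-di-tert-butylphenyl) phosphite, CO/H2, toluene, 80 °C) adds H and CHO syn with the formyl group on the less substituted C2, anti to the aryl group, to give the (1S,2R,3R)-tetralin-2-carbaldehyde F5. Reduction with NaBH4 in MeOH returns the route at 15. The main risk of this fallback is migration of the ring B alkene into conjugation before carbonylation.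

**Step 8.** Chloromethyllithium may decompose before it is captured by the hindered secondary boronate, the 1,2-shift may be incomplete, or stray n-BuLi may deprotonate the doubly benzylic C1–H. Fallback: setting out from 13, a Zweifel olefination (vinylmagnesium bromide, THF–DMSO; then I2, NaOMe, MeOH) transfers C2 to a vinyl group with retention and gives the 2-vinyl tetralin F6. Lemieux–Johnson cleavage (OsO4 cat., NaIO4, 2,6-lutidine, dioxane–H2O) gives the aldehyde F5 described under step 7, and NaBH4 returns the route at 15.

**Step 9.** The hindered 8-O-benzyl ether may be cleaved slowly, and the liberated catechol may oxidise in air during a long reaction. Fallback: setting out from 15, Lewis-acid debenzylation with BCl3 and pentamethylbenzene as cation scavenger (CH2Cl2, −78 °C) replaces hydrogenolysis and gives 16 directly without a new intermediate; the aryl methyl ethers should survive at this temperature.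

## Further compounds

F1 | step 5 | racemic cis-fused endo cycloadduct (rac-8; one enantiomer drawn, relative configuration as in 8) | COc1cc([C@H]2[C@H]3C(=O)C(=O)C(OC)=C[C@H]3CC(COCc3ccccc3)=C2)ccc1OCc1ccccc1
F2 | step 5 | racemic 1-(4-benzyloxy-3-methoxyphenyl)-3-(benzyloxymethyl)-6-methoxy-1,4-dihydronaphthalene-7,8-diol (rac-9) | COc1cc(C2c3c(cc(OC)c(O)c3O)CC(COCc3ccccc3)=C2)ccc1OCc1ccccc1
F3 | step 5 | racemic 7,8-bis(benzyloxy)-1-(4-benzyloxy-3-methoxyphenyl)-3-(benzyloxymethyl)-6-methoxy-1,4-dihydronaphthalene (rac-10) | COc1cc(C2c3c(cc(OC)c(OCc4ccccc4)c3OCc3ccccc3)CC(COCc3ccccc3)=C2)ccc1OCc1ccccc1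
F4 | step 5 | (1R)-7,8-bis(benzyloxy)-1-(4-benzyloxy-3-methoxyphenyl)-3-(benzyloxymethyl)-6-methoxy-1,4-dihydronaphthalene (ent-10) | COc1cc([C@@H]2c3c(cc(OC)c(OCc4ccccc4)c3OCc3ccccc3)CC(COCc3ccccc3)=C2)ccc1OCc1ccccc1
F5 | step 7 | (1S,2R,3R)-7,8-bis(benzyloxy)-1-(4-benzyloxy-3-methoxyphenyl)-3-(benzyloxymethyl)-6-methoxy-1,2,3,4-tetrahydronaphthalene-2-carbaldehyde | COc1cc([C@H]2c3c(cc(OC)c(OCc4ccccc4)c3OCc3ccccc3)C[C@@H](COCc3ccccc3)[C@@H]2C=O)ccc1OCc1ccccc1
F6 | step 8 | (1S,2R,3R)-7,8-bis(benzyloxy)-1-(4-benzyloxy-3-methoxyphenyl)-3-(benzyloxymethyl)-2-ethenyl-6-methoxy-1,2,3,4-tetrahydronaphthalene | COc1cc([C@H]2c3c(cc(OC)c(OCc4ccccc4)c3OCc3ccccc3)C[C@@H](COCc3ccccc3)[C@@H]2C=C)ccc1OCc1ccccc1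
F0 | step 9 | none | none
A1 | alternative 1 | all-trans 8-benzyloxy-1-(4-benzyloxy-3-methoxyphenyl)-2,3-bis(benzyloxymethyl)-6-methoxy-1,2,3,4-tetrahydronaphthalen-7-ol | COc1cc([C@H]2c3c(cc(OC)c(O)c3OCc3ccccc3)C[C@@H](COCc3ccccc3)[C@@H]2COCc4ccccc4)ccc1OCc1ccccc1
A2 | alternative 2 | all-trans 7-benzyloxy-3-(benzyloxymethyl)-1-(4-hydroxy-3-methoxyphenyl)-6-methoxy-8-(methoxymethoxy)-1,2,3,4-tetrahydronaphthalene-2-carbaldehyde | COc1cc([C@H]2c3c(cc(OC)c(OCc4ccccc4)c3OCOC)C[C@@H](COCc3ccccc3)[C@@H]2C=O)ccc1O
A3 | alternative 3 | dimethyl trans-2-(acetoxymethyl)-7,8-bis(benzyloxy)-1-(4-benzyloxy-3-methoxyphenyl)-5-bromo-6-methoxy-1,2-dihydronaphthalene-3,3(4H)-dicarboxylate | COc1cc([C@H]2c3c(c(Br)c(OC)c(OCc4ccccc4)c3OCc3ccccc3)CC(C(=O)OC)(C(=O)OC)[C@@H]2COC(C)=O)ccc1OCc1ccccc1
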